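**Retrosynthetic overview**

1. The strategy rests on the central six-membered ring, a fully substituted 1,4-benzoquinone: C1 and C4 are C=O, C2 and C5 carry OMe, C3 carries the 2-(2-methylbut-3-en-2-yl)indol-3-yl group (indole A) and C6 the indol-3-yl group (indole B). These six carbons map onto the four ring carbons of a squarate plus a two-carbon 1-methoxyvinyl unit.
2. Quinone 24 comes from hydroquinone 23 (Ag2O), and 23 from the protected hydroquinone 22 by fluoride deprotection.
3. 22 comes from cyclobutenone 19 by thermal 4π ring opening and 6π ring closure; the one ring-forming C–C bond joins the ketene carbon (former C1 of 19) to the vinyl CH that bears indole B.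
4. 19 comes from squarate adduct 15 and 3-lithiated indole A (1,2-addition, then 1,3-carbonyl transposition); 15 comes from dimethyl squarate 12 and the α-lithiated Z enol ether 11 of indole-3-carbaldehyde; indole A comes from a Madelung cyclisation.
5. Ring order: the pyrrole ring of indole A (step 2), then the central carbocycle (step 10); the four-membered ring and indole B are bought.

Key step: step 10

Remark on the chemistry: the quaternary ring carbon of 14, 15 and 19 is carried as a racemate because it becomes an sp2 carbon in step 10. Indole B carries N–Si(i-Pr)3, which shields indole C2 and has no chelating atom, so that t-BuLi in step 7 should deprotonate the enol ether and not the ring. Indole A, whose nitrogen sits beside a tert-alkyl group, carries the slimmer CH2OCH2CH2SiMe3 (SEM) group.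

**Route**

Step 1
Reactants: 1 2,2-dimethylbut-3-enoic acid; 2 o-toluidine
Product: 4 2,2-dimethyl-N-(2-methylphenyl)but-3-enamide, via 2,2-dimethylbut-3-enoyl chloride 3 (not isolated)
Conditions: (COCl)2, DMF (cat.), CH2Cl2, 0 °C → rt, evaporate; then 2, Et3N, CH2Cl2, 0 °C → rt
Reagents that add atoms: none
Why: Acyl chloride formation followed by N-acylation of the aniline (amide coupling) should be clean because the α-carbon is quaternary, so neither ketene formation nor migration of the double bond into conjugation can occur.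

Step 2
Reactants: 4 2,2-dimethyl-N-(2-methylphenyl)but-3-enamide
Product: 6 2-(2-methylbut-3-en-2-yl)-1H-indole, via dilithiated amide 5 (not isolated)
Conditions: n-BuLi (3 equiv), THF, −20 °C → rt; H2O
Reagents that add atoms: none
Why: This is a Madelung indole synthesis under organolithium conditions, in which deprotonation of N–H and of the ortho methyl group gives 5, the benzylic carbanion adds to the amidate carbon and loss of lithium hydroxide on work-up aromatises the new pyrrole ring, the quaternary α-carbon ruling out enolisation of the amide.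

Step 3
Reactants: 6 2-(2-methylbut-3-en-2-yl)-1H-indole
Product: 7 2-(2-methylbut-3-en-2-yl)-1-{[2-(trimethylsilyl)ethoxy]methyl}indole
Conditions: NaH, DMF, 0 °C; SEMCl, 0 °C → rt
Reagents that add atoms: 2-(trimethylsilyl)ethoxymethyl chloride (SEMCl), C[Si](C)(C)CCOCCl
Why: N-Alkylation of the sodium indolide with the reactive chloromethyl ether (SN2) should succeed despite the neighbouring tert-alkyl group because only a CH2 group is brought next to it.

Step 4
Reactants: 7 2-(2-methylbut-3-en-2-yl)-1-{[2-(trimethylsilyl)ethoxy]methyl}indole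
Product: 8 3-bromo-2-(2-methylbut-3-en-2-yl)-1-{[2-(trimethylsilyl)ethoxy]methyl}indole
Conditions: NBS, THF, −78 → 0 °C, dark
Reagents that add atoms: N-bromosuccinimide, O=C1CCC(=O)N1Br
Why: Electrophilic aromatic bromination of an N-alkylindole takes place at C3, its most nucleophilic carbon, much faster than bromination of the isolated monosubstituted alkene in an aprotic solvent at low temperature.

Step 5
Reactants: 9 indole-3-carbaldehyde
Product: 10 1-(triisopropylsilyl)indole-3-carbaldehyde
Conditions: NaH, THF, 0 °C; i-Pr3SiCl, 0 °C → rt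
Reagents that add atoms: triisopropylsilyl chloride, CC(C)[Si](Cl)(C(C)C)C(C)C
Why: N-Silylation of the indolide anion gives a base-stable N–Si bond whose bulk shields indole C2 and offers no chelating atom, which is what the site-selective lithiation in step 7 needs.

Step 6
Reactants: 10 1-(triisopropylsilyl)indole-3-carbaldehyde
Product: 11 (Z)-3-(2-methoxyvinyl)-1-(triisopropylsilyl)indole
Conditions: Ph3P(CH2OMe)Cl, NaN(SiMe3)2, THF, 0 °C; then 10, 0 °C → rt; Z isomer separated on Et3N-deactivated SiO2
Reagents that add atoms: (methoxymethyl)triphenylphosphonium chloride, COC[P+](c1ccccc1)(c1ccccc1)c1ccccc1.[Cl-]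
Why: Wittig methoxymethylenation of the aldehyde should give the enol ether as a mixture of geometric isomers, from which the Z isomer (methoxy cis to the indole, so that its α-hydrogen is trans to the indole) is taken on after chromatography.

Step 7
Reactants: 11 (Z)-3-(2-methoxyvinyl)-1-(triisopropylsilyl)indole; 12 dimethyl squarate
Product: 14 racemic 4-hydroxy-2,3-dimethoxy-4-[(Z)-1-methoxy-2-(1-triisopropylsilylindol-3-yl)vinyl]cyclobut-2-en-1-one, via α-methoxyvinyllithium 13 (not isolated)
Conditions: 11, t-BuLi (1.05 equiv), THF, −78 → −20 °C; cannulate into 12, THF, −78 °C; aq NH4Cl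
Reagents that add atoms: none
Why: α-Lithiation of the vinyl ether at its oxygen-bearing carbon (with retention of the double-bond geometry) gives 13, which adds 1,2 to one carbonyl of the squarate to give the tertiary alcohol as a racemate, the new quaternary stereocentre needing no control because it becomes an sp2 ring carbon in step 10.

Step 8
Reactants: 14 racemic 4-hydroxy-2,3-dimethoxy-4-[(Z)-1-methoxy-2-(1-triisopropylsilylindol-3-yl)vinyl]cyclobut-2-en-1-one
Product: 15 racemic 4-(tert-butyldimethylsilyloxy)-2,3-dimethoxy-4-[(Z)-1-methoxy-2-(1-triisopropylsilylindol-3-yl)vinyl]cyclobut-2-en-1-one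
Conditions: TBSOTf, 2,6-lutidine, CH2Cl2, −78 → 0 °C
Reagents that add atoms: tert-butyldimethylsilyl triflate, CC(C)(C)[Si](C)(C)OS(=O)(=O)C(F)(F)F
Why: Silylation of the hindered tertiary alcohol with a silyl triflate and a hindered pyridine base should be fast at low temperature, and the silyl ether removes the acidic proton before the second organolithium addition and supplies the oxygen donor that steers the ring opening in step 10.

Step 9
Reactants: 8 3-bromo-2-(2-methylbut-3-en-2-yl)-1-{[2-(trimethylsilyl)ethoxy]methyl}indole; 15 racemic 4-(tert-butyldimethylsilyloxy)-2,3-dimethoxy-4-[(Z)-1-methoxy-2-(1-triisopropylsilylindol-3-yl)vinyl]cyclobut-2-en-1-one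
Product: 19 racemic 4-(tert-butyldimethylsilyloxy)-2-methoxy-4-[(Z)-1-methoxy-2-(1-triisopropylsilylindol-3-yl)vinyl]-3-[2-(2-methylbut-3-en-2-yl)-1-{[2-(trimethylsilyl)ethoxy]methyl}indol-3-yl]cyclobut-2-en-1-one, via 3-lithioindole 16 (not isolated), via lithium alkoxide adduct 17 (not isolated), via tertiary trifluoroacetate 18 (not isolated)
Conditions: 8, t-BuLi (2 equiv), THF, −78 °C; then 15, −78 → −40 °C; (CF3CO)2O, −78 °C; aq NaHCO3, −78 °C → rt
Reagents that add atoms: water, O
Why: Bromine–lithium exchange gives 16, which adds 1,2 to the remaining ring carbonyl to give 17, trifluoroacetylation to 18 turns the tertiary oxygen into a leaving group, and ionisation to a cyclobutenyl cation stabilised by indole A and by the distal methoxy group lets water add at the methoxy-bearing terminus with loss of methanol (1,3-carbonyl transposition of a vinylogous ester adduct), while a conjugate addition–elimination of 16 at the β-methoxy carbon would lead to the same constitution.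

Step 10
Reactants: 19 racemic 4-(tert-butyldimethylsilyloxy)-2-methoxy-4-[(Z)-1-methoxy-2-(1-triisopropylsilylindol-3-yl)vinyl]-3-[2-(2-methylbut-3-en-2-yl)-1-{[2-(trimethylsilyl)ethoxy]methyl}indol-3-yl]cyclobut-2-en-1-one
Product: 22 4-(tert-butyldimethylsilyloxy)-2,5-dimethoxy-3-[2-(2-methylbut-3-en-2-yl)-1-{[2-(trimethylsilyl)ethoxy]methyl}indol-3-yl]-6-(1-triisopropylsilylindol-3-yl)phenol, via dienylketene 20 (not isolated), via 2,4-cyclohexadienone 21 (not isolated)
Conditions: toluene (degassed, 0.01 M), 110 °C, Ar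
Reagents that add atoms: none
Why: Heating opens the cyclobutenone by a conrotatory 4π electrocyclic cleavage of the C1–C4 bond, the siloxy group rotating outward so that the methoxyvinyl arm lies cis to the ketene in dienylketene 20. A thermal disrotatory 6π electrocyclisation then joins the ketene carbon to the vinyl CH carbon that carries indole B, which forms the C(=O)–C(indol-3-yl) bond and closes the central six-membered ring as 2,4-cyclohexadienone 21. Enolisation of 21 removes its only sp3 ring carbon and gives the phenol, so no stereocentre remains and the racemic centre of 19 is lost. The closest known reaction is the thermal ring expansion of squarate-derived 4-alkenyl-4-oxycyclobutenones to hydroquinones (Moore rearrangement). The step needs torquoselectivity and a single cyclisation partner: the oxygen donor on C4 enforces outward rotation (the wrong rotamer can only revert to 19), the Z enol ether keeps indole B outside the closing termini, and indole A on C3 is not part of any six-electron array with the ketene. The substitution pattern (methoxy groups para, indoles para) was fixed in steps 7 and 9 and cannot change here.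

Step 11
Reactants: 22 4-(tert-butyldimethylsilyloxy)-2,5-dimethoxy-3-[2-(2-methylbut-3-en-2-yl)-1-{[2-(trimethylsilyl)ethoxy]methyl}indol-3-yl]-6-(1-triisopropylsilylindol-3-yl)phenol
Product: 23 2,5-dimethoxy-3-[2-(2-methylbut-3-en-2-yl)-1H-indol-3-yl]-6-(1H-indol-3-yl)benzene-1,4-diol
Conditions: Bu4NF (1 M in THF, excess), H2NCH2CH2NH2, DMF (degassed), 80 °C, Ar; acidic aqueous work-up under Ar
Reagents that add atoms: none
Why: Fluoride cleaves the O–Si and N–Si bonds directly and the N–CH2OCH2CH2SiMe3 group by β-elimination of ethylene and loss of formaldehyde, which ethylenediamine traps as imidazolidine, and exclusion of oxygen keeps the product as the hydroquinone, which does not react with the amine, until the amine has been washed out.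

Step 12
Reactants: 23 2,5-dimethoxy-3-[2-(2-methylbut-3-en-2-yl)-1H-indol-3-yl]-6-(1H-indol-3-yl)benzene-1,4-diol
Product: 24 2,5-dimethoxy-3-[2-(2-methylbut-3-en-2-yl)-1H-indol-3-yl]-6-(1H-indol-3-yl)cyclohexa-2,5-diene-1,4-dione (target)
Conditions: Ag2O, Na2SO4, Et2O, rt
Reagents that add atoms: none
Why: Ag2O is a mild two-electron oxidant that converts a hydroquinone into the para-quinone under neutral conditions (hydroquinone oxidation) and should leave the free indole N–H groups, the methoxy groups and the terminal alkene untouched.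

**Compound list**

1 | 2,2-dimethylbut-3-enoic acid | C=CC(C)(C)C(=O)O | starting material
2 | o-toluidine (2-methylaniline) | Cc1ccccc1N | starting material
3 | 2,2-dimethylbut-3-enoyl chloride | C=CC(C)(C)C(=O)Cl | intermediate
4 | 2,2-dimethyl-N-(2-methylphenyl)but-3-enamide | C=CC(C)(C)C(=O)Nc1ccccc1C | intermediate
5 | dilithiated amide (N-lithio amidate with benzylic CH2Li) | [Li]Cc1ccccc1N([Li])C(=O)C(C)(C)C=C | intermediate
6 | 2-(2-methylbut-3-en-2-yl)-1H-indole (indole A) | C=CC(C)(C)c1cc2ccccc2[nH]1 | intermediate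
7 | 2-(2-methylbut-3-en-2-yl)-1-{[2-(trimethylsilyl)ethoxy]methyl}indole | C=CC(C)(C)c1cc2ccccc2n1COCC[Si](C)(C)C | intermediate
8 | 3-bromo-2-(2-methylbut-3-en-2-yl)-1-{[2-(trimethylsilyl)ethoxy]methyl}indole | C=CC(C)(C)c1c(Br)c2ccccc2n1COCC[Si](C)(C)C | intermediate
9 | indole-3-carbaldehyde | O=Cc1c[nH]c2ccccc12 | starting material
10 | 1-(triisopropylsilyl)indole-3-carbaldehyde | O=Cc1cn([Si](C(C)C)(C(C)C)C(C)C)c2ccccc12 | intermediate
11 | (Z)-3-(2-methoxyvinyl)-1-(triisopropylsilyl)indole | CO/C=C\c1cn([Si](C(C)C)(C(C)C)C(C)C)c2ccccc12 | intermediate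
12 | dimethyl squarate (3,4-dimethoxycyclobut-3-ene-1,2-dione) | COC1=C(OC)C(=O)C1=O | starting material
13 | [(Z)-1-methoxy-2-(1-triisopropylsilylindol-3-yl)vinyl]lithium (lithium trans to the indole) | CO/C([Li])=C\c1cn([Si](C(C)C)(C(C)C)C(C)C)c2ccccc12 | intermediate
14 | racemic 4-hydroxy-2,3-dimethoxy-4-[(Z)-1-methoxy-2-(1-triisopropylsilylindol-3-yl)vinyl]cyclobut-2-en-1-one | COC1=C(OC)C(O)(/C(OC)=C/c2cn([Si](C(C)C)(C(C)C)C(C)C)c3ccccc23)C1=O | intermediate
15 | racemic 4-(tert-butyldimethylsilyloxy)-2,3-dimethoxy-4-[(Z)-1-methoxy-2-(1-triisopropylsilylindol-3-yl)vinyl]cyclobut-2-en-1-one | COC1=C(OC)C(O[Si](C)(C)C(C)(C)C)(/C(OC)=C/c2cn([Si](C(C)C)(C(C)C)C(C)C)c3ccccc23)C1=O | intermediate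
16 | 3-lithio-2-(2-methylbut-3-en-2-yl)-1-{[2-(trimethylsilyl)ethoxy]methyl}indole | C=CC(C)(C)c1c([Li])c2ccccc2n1COCC[Si](C)(C)C | intermediate
17 | lithium alkoxide of the 1,2-adduct of 16 with 15 (1-indolyl-2,3-dimethoxy-4-siloxy-4-alkenylcyclobut-2-en-1-olate, diastereomer mixture) | [Li]OC1(c2c(C(C)(C)C=C)n(COCC[Si](C)(C)C)c3ccccc23)C(OC)=C(OC)C1(O[Si](C)(C)C(C)(C)C)/C(OC)=C/c1cn([Si](C(C)C)(C(C)C)C(C)C)c2ccccc12 | intermediate
18 | trifluoroacetate ester of the tertiary alcohol of 17 (diastereomer mixture) | O=C(OC1(c2c(C(C)(C)C=C)n(COCC[Si](C)(C)C)c3ccccc23)C(OC)=C(OC)C1(O[Si](C)(C)C(C)(C)C)/C(OC)=C/c1cn([Si](C(C)C)(C(C)C)C(C)C)c2ccccc12)C(F)(F)F | intermediate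
19 | racemic 4-(tert-butyldimethylsilyloxy)-2-methoxy-4-[(Z)-1-methoxy-2-(1-triisopropylsilylindol-3-yl)vinyl]-3-[2-(2-methylbut-3-en-2-yl)-1-{[2-(trimethylsilyl)ethoxy]methyl}indol-3-yl]cyclobut-2-en-1-one | O=C1C(OC)=C(c2c(C(C)(C)C=C)n(COCC[Si](C)(C)C)c3ccccc23)C1(O[Si](C)(C)C(C)(C)C)/C(OC)=C/c1cn([Si](C(C)C)(C(C)C)C(C)C)c2ccccc12 | intermediate
20 | dienylketene from 19 (ketene-bearing carbon and methoxyvinyl arm cis on the central double bond, indole B trans to the chain on the terminal double bond) | O=C=C(OC)/C(c1c(C(C)(C)C=C)n(COCC[Si](C)(C)C)c2ccccc12)=C(O[Si](C)(C)C(C)(C)C)\C(OC)=C\c1cn([Si](C(C)C)(C(C)C)C(C)C)c2ccccc12 | intermediate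
21 | racemic 4-(tert-butyldimethylsilyloxy)-2,5-dimethoxy-3-(N-SEM indole A)-6-(N-triisopropylsilyl indole B)cyclohexa-2,4-dien-1-one | O=C1C(OC)=C(c2c(C(C)(C)C=C)n(COCC[Si](C)(C)C)c3ccccc23)C(O[Si](C)(C)C(C)(C)C)=C(OC)C1c1cn([Si](C(C)C)(C(C)C)C(C)C)c2ccccc12 | intermediate
22 | 4-(tert-butyldimethylsilyloxy)-2,5-dimethoxy-3-[2-(2-methylbut-3-en-2-yl)-1-{[2-(trimethylsilyl)ethoxy]methyl}indol-3-yl]-6-(1-triisopropylsilylindol-3-yl)phenol | Oc1c(OC)c(c2c(C(C)(C)C=C)n(COCC[Si](C)(C)C)c3ccccc23)c(O[Si](C)(C)C(C)(C)C)c(OC)c1c1cn([Si](C(C)C)(C(C)C)C(C)C)c2ccccc12 | intermediate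
23 | 2,5-dimethoxy-3-[2-(2-methylbut-3-en-2-yl)-1H-indol-3-yl]-6-(1H-indol-3-yl)benzene-1,4-diol | Oc1c(OC)c(c2c(C(C)(C)C=C)[nH]c3ccccc23)c(O)c(OC)c1c1c[nH]c2ccccc12 | intermediate
24 | 2,5-dimethoxy-3-[2-(2-methylbut-3-en-2-yl)-1H-indol-3-yl]-6-(1H-indol-3-yl)cyclohexa-2,5-diene-1,4-dione (CNP0103667.0) | C=CC(C)(C)c1[nH]c2ccccc2c1C1=C(OC)C(=O)C(c2c[nH]c3ccccc23)=C(OC)C1=O | target

**Step count and risks**

Total step count: 12. Longest linear sequence: 8 steps (steps 1–4 and 9–12, or steps 5–12).

Steps most likely to fail: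

1. Step 9. The lithiated carbon of 16 lies between a tert-alkyl group and the benzo ring, and the carbonyl of 15 sits next to a fully substituted siloxy carbon. Carbonyl addition may therefore be too slow to compete with protonation or electron transfer, and the acid released in the transposition may hydrolyse or isomerise the enol ether arm. The fallback sets out from 8, 11 and 12 and comes back to the route at 23. Lithiated 16 (made from 8 as in step 9) is added to the unhindered carbonyl of 12 and the mixture is quenched with (CF3CO)2O to give 3-methoxy-4-(N-SEM indole A)cyclobut-3-ene-1,2-dione F1. Enol ether 11 is treated with Br2 in CH2Cl2 at −78 °C to give the dibromide F2, which is dehydrobrominated in the same flask with DBU to the vinyl bromide F3. Bromine–lithium exchange with t-BuLi gives the vinyllithium F4, which adds to the more electrophilic carbonyl of F1 (the one next to the methoxy-bearing carbon) to give the 4-hydroxycyclobutenone F5. Heating F5 in toluene at 110 °C gives the same kind of ring expansion, now closing between the ketene carbon and the methoxy-bearing vinyl carbon, and should give the hydroquinone F6, which has the substitution pattern of 22 without the silyl ether. F6 is deprotected under the conditions of step 11 to give 23.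

2. Step 7. Deprotonation may take place at a ring position of indole B instead of the vinyl carbon, or t-BuLi may add across the styrene-like double bond with loss of methoxide. In addition, only the Z isomer from step 6 places the lithium trans to the indole. The fallback sets out from 10 and comes back to the route at 13. Methoxymethyl p-tolyl sulfoxide is deprotonated with LiN(i-Pr)2 in THF at −78 °C and added to 10 to give the β-hydroxy sulfoxide F7. Dehydration with MsCl and Et3N, then DBU, gives the α-methoxyvinyl sulfoxide F8, and the isomer with the sulfinyl group trans to the indole is separated. Sulfoxide–lithium exchange with t-BuLi in THF at −78 °C, which retains the double-bond geometry, generates 13 without any deprotonation step, and 13 is added to 12 as in step 7.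

3. Step 11. Traces of oxygen may oxidise the electron-rich hydroquinone while ethylenediamine is still present, after which the amine displaces a methoxy group of the quinone. Cleavage of the N–CH2 group on the hindered nitrogen of indole A may also stall at the N-hydroxymethyl stage. The fallback sets out from 22 and comes back to the route at 24. Bu4NF in THF at 0 °C removes only the O-silyl and N-silyl groups and gives the N-SEM hydroquinone F9. Ag2O oxidation gives the N-SEM quinone F10. BF3·OEt2 in CH2Cl2 at 0 °C cleaves the SEM ether to the N-hydroxymethyl quinone F11. Catalytic NaOMe in dry MeOH at 0 °C then releases formaldehyde to give 24; under these conditions methoxide exchange at the two methoxy-bearing quinone carbons is degenerate.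

**Further compounds**

F1 | step 9 | 3-methoxy-4-[2-(2-methylbut-3-en-2-yl)-1-{[2-(trimethylsilyl)ethoxy]methyl}indol-3-yl]cyclobut-3-ene-1,2-dione | COC1=C(c2c(C(C)(C)C=C)n(COCC[Si](C)(C)C)c3ccccc23)C(=O)C1=O
F2 | step 9 | 3-(1,2-dibromo-2-methoxyethyl)-1-(triisopropylsilyl)indole (diastereomer mixture) | COC(Br)C(Br)c1cn([Si](C(C)C)(C(C)C)C(C)C)c2ccccc12
F3 | step 9 | 3-(1-bromo-2-methoxyvinyl)-1-(triisopropylsilyl)indole (mixture of geometric isomers) | COC=C(Br)c1cn([Si](C(C)C)(C(C)C)C(C)C)c2ccccc12
F4 | step 9 | [2-methoxy-1-(1-triisopropylsilylindol-3-yl)vinyl]lithium | COC=C([Li])c1cn([Si](C(C)C)(C(C)C)C(C)C)c2ccccc12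
F5 | step 9 | racemic 4-hydroxy-3-methoxy-4-[2-methoxy-1-(1-triisopropylsilylindol-3-yl)vinyl]-2-[2-(2-methylbut-3-en-2-yl)-1-{[2-(trimethylsilyl)ethoxy]methyl}indol-3-yl]cyclobut-2-en-1-one | O=C1C(c2c(C(C)(C)C=C)n(COCC[Si](C)(C)C)c3ccccc23)=C(OC)C1(O)C(=COC)c1cn([Si](C(C)C)(C(C)C)C(C)C)c2ccccc12
F6 | step 9 | 2,5-dimethoxy-3-[2-(2-methylbut-3-en-2-yl)-1-{[2-(trimethylsilyl)ethoxy]methyl}indol-3-yl]-6-(1-triisopropylsilylindol-3-yl)benzene-1,4-diol | Oc1c(OC)c(c2c(C(C)(C)C=C)n(COCC[Si](C)(C)C)c3ccccc23)c(O)c(OC)c1c1cn([Si](C(C)C)(C(C)C)C(C)C)c2ccccc12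
F7 | step 7 | 2-methoxy-2-(4-methylphenylsulfinyl)-1-(1-triisopropylsilylindol-3-yl)ethanol (diastereomer mixture) | COC(C(O)c1cn([Si](C(C)C)(C(C)C)C(C)C)c2ccccc12)S(=O)c1ccc(C)cc1
F8 | step 7 | (E)-3-[2-methoxy-2-(4-methylphenylsulfinyl)vinyl]-1-(triisopropylsilyl)indole (sulfinyl trans to the indole, racemic at sulfur) | CO/C(=C\c1cn([Si](C(C)C)(C(C)C)C(C)C)c2ccccc12)S(=O)c1ccc(C)cc1
F9 | step 11 | 2,5-dimethoxy-3-[2-(2-methylbut-3-en-2-yl)-1-{[2-(trimethylsilyl)ethoxy]methyl}indol-3-yl]-6-(1H-indol-3-yl)benzene-1,4-diol | Oc1c(OC)c(c2c(C(C)(C)C=C)n(COCC[Si](C)(C)C)c3ccccc23)c(O)c(OC)c1c1c[nH]c2ccccc12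
F10 | step 11 | 2,5-dimethoxy-3-[2-(2-methylbut-3-en-2-yl)-1-{[2-(trimethylsilyl)ethoxy]methyl}indol-3-yl]-6-(1H-indol-3-yl)cyclohexa-2,5-diene-1,4-dione | C=CC(C)(C)c1n(COCC[Si](C)(C)C)c2ccccc2c1C1=C(OC)C(=O)C(c2c[nH]c3ccccc23)=C(OC)C1=O
F11 | step 11 | 3-[1-(hydroxymethyl)-2-(2-methylbut-3-en-2-yl)indol-3-yl]-2,5-dimethoxy-6-(1H-indol-3-yl)cyclohexa-2,5-diene-1,4-dione | C=CC(C)(C)c1n(CO)c2ccccc2c1C1=C(OC)C(=O)C(c2c[nH]c3ccccc23)=C(OC)C1=O
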